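**Retrosynthetic overview**
- Last disconnection: the two C–C bonds to the picolyl carbons, giving a chiral dibromo bicycle and two molecules of 3-picoline (the pyridine rings are bought, not built).
- Key disconnection: the cis-fused cyclopentane/isoxazolidine pair is opened in one retro-[3+2] to the N-alkyl nitrone of a (Z)-5-alkenal, i.e. an aldehyde plus an N-alkylhydroxylamine.
- The forward cycloaddition is run under a chiral Brønsted acid so that C3, C3a and C6a arise together in one enantiomeric series.
- Aldehyde arm: Wittig reaction of an ω-bromoalkyl ylide with the lactol of 5-hydroxypentanal, then oxidation. Hydroxylamine arm: N-alkylation of N,O-bis-Boc-hydroxylamine with 1,12-dibromododecane, then acid.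
- Ring order: cyclopentane (C6a–C3a bond) and isoxazolidine (O2–C3 bond) close in the same cycloaddition; no ring is formed afterwards.

The enantiomer of the acid catalyst is chosen to give the (3S,3aS,6aR) series; the sense of induction is read from the first run.

**Route**

Step 1
Reactants: 1 1,8-dibromooctane; 2 triphenylphosphine
Product: 3 (8-bromooctyl)triphenylphosphonium bromide
Conditions: 1 (4 equiv), toluene, reflux, 24 h; filter the precipitated salt
Reagents that add atoms: none
Why: SN2 quaternisation of the phosphine by a primary bromide, where the excess of dibromide and precipitation of the mono-salt from toluene suppress the bis-salt; no stereocentre is involved.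

Step 2
Reactants: 3 (8-bromooctyl)triphenylphosphonium bromide; 4 tetrahydro-2H-pyran-2-ol
Product: 6 (Z)-13-bromotridec-5-en-1-ol, via phosphonium ylide 5 (not isolated)
Conditions: 3 (2.2 equiv), NaN(SiMe3)2 (2.1 equiv), THF, −78 °C, 30 min; then 4 (1.0 equiv), −78 → 0 °C, 3 h; aq NH4Cl
Reagents that add atoms: none
Why: Wittig olefination of the open hydroxy-aldehyde form of the lactol with a non-stabilised ylide under lithium-free kinetic control gives the (Z)-alkene (about 95:5), the geometry that later fixes the C3/C3a relationship, and the primary C–Br bond survives at or below 0 °C.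

Step 3
Reactants: 6 (Z)-13-bromotridec-5-en-1-ol
Product: 7 (Z)-13-bromotridec-5-enal
Conditions: 2,2,6,6-tetramethylpiperidin-1-oxyl (10 mol %), PhI(OAc)2 (1.1 equiv), CH2Cl2, 20 °C
Reagents that add atoms: none
Why: oxoammonium-mediated (nitroxyl/PhI(OAc)2) oxidation of a primary alcohol stops at the aldehyde and leaves the (Z)-alkene and the bromide untouched.

Step 4
Reactants: 8 1,12-dibromododecane; 9 tert-butyl N-[(tert-butoxycarbonyl)oxy]carbamate
Product: 10 tert-butyl N-(12-bromododecyl)-N-[(tert-butoxycarbonyl)oxy]carbamate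
Conditions: 8 (4 equiv), K2CO3 (1.5 equiv), DMF, 40 °C, 16 h
Reagents that add atoms: none
Why: SN2 N-alkylation of the acidic N–H of the doubly acylated hydroxylamine, in which oxygen is blocked so only nitrogen reacts and the excess of dibromide prevents double substitution.

Step 5
Reactants: 10 tert-butyl N-(12-bromododecyl)-N-[(tert-butoxycarbonyl)oxy]carbamate
Product: 11 N-(12-bromododecyl)hydroxylamine hydrochloride
Conditions: 4 M HCl in 1,4-dioxane, 20 °C, 4 h; filter the salt
Reagents that add atoms: hydrogen chloride, Cl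
Why: acidolysis of both Boc groups (tert-butyl cation loss, then decarboxylation) frees the N-alkylhydroxylamine, and isolating it as the hydrochloride prevents self-alkylation by its own bromide.

Step 6
Reactants: 7 (Z)-13-bromotridec-5-enal; 11 N-(12-bromododecyl)hydroxylamine hydrochloride
Product: 14 (3S,3aS,6aR)-1-(12-bromododecyl)-3-(7-bromoheptyl)hexahydro-1H-cyclopenta[c]isoxazole, via free hydroxylamine 12 (not isolated), via nitrone 13 (not isolated)
Conditions: NaHCO3 (1.5 equiv), MgSO4, CH2Cl2, 0 °C, 1 h, filter, evaporate below 20 °C; then 3,3'-bis(2,4,6-triisopropylphenyl)-1,1'-binaphthalene-2,2'-diyl N-triflylphosphoramide (10 mol %, the enantiomer that furnishes (3S,3aS,6aR)-14), 4 Å molecular sieves, toluene (0.05 M), −20 °C; aq NaHCO3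
Reagents that add atoms: none
Why: Proposed new method: the strong chiral acid protonates (or tightly hydrogen-bonds) the nitrone oxygen, and the resulting N-hydroxyiminium/phosphoramidate contact ion pair, with a much lower LUMO than the free nitrone, is attacked by the tethered (Z)-dialkyl alkene in a concerted but asynchronous (C–C bond leading) intramolecular nitrone–alkene [3+2] cycloaddition (LeBel type) at a temperature where the uncatalysed reaction is negligible; the three-carbon tether allows only the cis ring fusion, suprafacial addition to the (Z)-alkene places H3 and H3a cis, and the triisopropylphenyl walls of the bound anion select the enantiotopic face of the C=N bond, so C3, C3a and C6a are set together; the closest known reaction types are the chiral N-triflylphosphoramide-catalysed nitrone/vinyl ether [3+2] and the chiral Brønsted acid-catalysed intramolecular hydrazone/alkene [3+2].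

Step 7
Reactants: 14 (3S,3aS,6aR)-1-(12-bromododecyl)-3-(7-bromoheptyl)hexahydro-1H-cyclopenta[c]isoxazole; 15 3-methylpyridine
Product: 17 pyrinodemin B, via 3-picolyllithium 16 (not isolated)
Conditions: 15 (3.0 equiv), LiN(iPr)2 (2.8 equiv), THF, −78 → −40 °C, 1 h; then 14, THF, −78 → 20 °C; aq NH4Cl
Reagents that add atoms: none
Why: lateral lithiation of 3-picoline followed by double SN2 alkylation at the two primary bromides lengthens each arm by one CH2 and a pyridine ring, while the three stereocentres and the N–O bond are not touched at low temperature.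

**Compound list**
1 | 1,8-dibromooctane | BrCCCCCCCCBr | starting material
2 | triphenylphosphine | c1ccccc1P(c1ccccc1)c1ccccc1 | starting material
3 | (8-bromooctyl)triphenylphosphonium bromide | [Br-].BrCCCCCCCC[P+](c1ccccc1)(c1ccccc1)c1ccccc1 | intermediate
4 | tetrahydro-2H-pyran-2-ol (lactol of 5-hydroxypentanal, racemic) | OC1CCCCO1 | starting material
5 | (8-bromooctylidene)triphenylphosphorane (ylide) | BrCCCCCCCC=P(c1ccccc1)(c1ccccc1)c1ccccc1 | intermediate
6 | (Z)-13-bromotridec-5-en-1-ol | OCCCC/C=C\CCCCCCCBr | intermediate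
7 | (Z)-13-bromotridec-5-enal | O=CCCC/C=C\CCCCCCCBr | intermediate
8 | 1,12-dibromododecane | BrCCCCCCCCCCCCBr | starting material
9 | tert-butyl N-[(tert-butoxycarbonyl)oxy]carbamate (N,O-bis-Boc-hydroxylamine) | CC(C)(C)OC(=O)NOC(=O)OC(C)(C)C | starting material
10 | tert-butyl N-(12-bromododecyl)-N-[(tert-butoxycarbonyl)oxy]carbamate | CC(C)(C)OC(=O)N(CCCCCCCCCCCCBr)OC(=O)OC(C)(C)C | intermediate
11 | N-(12-bromododecyl)hydroxylamine hydrochloride | Cl.ONCCCCCCCCCCCCBr | intermediate
12 | N-(12-bromododecyl)hydroxylamine (free base) | ONCCCCCCCCCCCCBr | intermediate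
13 | (Z)-nitrone, N-[(1Z,5Z)-13-bromotridec-5-en-1-ylidene]-12-bromododecan-1-amine N-oxide | [O-]/[N+](CCCCCCCCCCCCBr)=C\CCC/C=C\CCCCCCCBr | intermediate
14 | (3S,3aS,6aR)-1-(12-bromododecyl)-3-(7-bromoheptyl)hexahydro-1H-cyclopenta[c]isoxazole (cis ring fusion, H3/H3a cis) | BrCCCCCCCCCCCCN1O[C@@H](CCCCCCCBr)[C@H]2CCC[C@H]21 | intermediate
15 | 3-methylpyridine (3-picoline) | Cc1cccnc1 | starting material
16 | (pyridin-3-ylmethyl)lithium | [Li]Cc1cccnc1 | intermediate
17 | pyrinodemin B, (3S,3aS,6aR)-3-[8-(pyridin-3-yl)octyl]-1-[13-(pyridin-3-yl)tridecyl]hexahydro-1H-cyclopenta[c]isoxazole | c1cncc(CCCCCCCCCCCCCN2O[C@@H](CCCCCCCCc3cccnc3)[C@H]3CCC[C@H]32)c1 | target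

**Step count**
Total: 7 steps. Longest linear sequence: 5 steps (steps 1, 2, 3, 6, 7).

**Three steps most likely to fail**

Step 6 is the main risk. The basic isoxazolidine product can hold the acid and stop turnover, the ee may be low, the acid may give some bridged regioisomer, and the aliphatic nitrone may self-condense. The fallback replaces catalyst control by a carbohydrate auxiliary on nitrogen; it sets out from 7 and comes back at 14. Commercial 2,3:5,6-di-O-isopropylidene-α-D-mannofuranose is converted with NH2OH·HCl/NaHCO3 in aqueous ethanol into 2,3:5,6-di-O-isopropylidene-D-mannose oxime F1. Heating F1 with 7 in CHCl3 at 60 °C gives the N-(α-D-mannofuranosyl) nitrone F2, which cyclises in the same flask to the N-glycosyl isoxazolidine F3. F3 and its isomer at the three new centres are diastereomers, so F3 is purified by chromatography whatever the ratio. NH2OH·HCl/NaOAc in aqueous MeOH at 60 °C removes the sugar as its oxime and leaves the N–H isoxazolidine F4. F4 is N-alkylated with an excess of 8 (K2CO3, NaI cat., MeCN, 60 °C) to give 14.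

Step 7 is the second risk. Lithiation of 3-picoline is incomplete at equilibrium, the amide base can eliminate HBr from the primary bromides, and a strong base may open the isoxazolidine. The fallback replaces the carbanion alkylation by olefination and reduction; it sets out from 14 and comes back at 17. Heating 14 with PPh3 (2.5 equiv, MeCN, 80 °C) gives the bis(phosphonium) dibromide F5. NaN(SiMe3)2 in THF at −78 °C followed by pyridine-3-carbaldehyde gives the bis(pyridylalkene) F6 (mainly Z,Z; the geometry is lost in the next operation). Diimide, generated from 2-nitrobenzenesulfonohydrazide and Et3N in CH2Cl2 at 20 °C, saturates both C=C bonds without cleaving the N–O bond and gives 17.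

Step 2 is the third risk. The ylide carries its own primary bromide and the lactol opens slowly, so ylide alkylation, ether formation and a lower Z:E ratio can all cost yield. The fallback replaces the Wittig reaction by alkyne alkylation and semi-hydrogenation; it sets out from 4 and comes back at 6. Lactol 4 with dimethyl (1-diazo-2-oxopropyl)phosphonate and K2CO3 in MeOH (Ohira–Bestmann homologation) gives hex-5-yn-1-ol F7, which can also be bought. Its dianion (n-BuLi, 2.1 equiv, THF/DMPU, −78 → 0 °C) is alkylated on carbon with 1,7-dibromoheptane (4 equiv) to give 13-bromotridec-5-yn-1-ol F8. Hydrogenation (H2, 1 atm) over Pd/CaCO3 poisoned with Pb(OAc)2 and quinoline gives the (Z)-alkene 6.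

**Further compounds**
F1 | step 6 | 2,3:5,6-di-O-isopropylidene-D-mannose (E)-oxime | O/N=C/[C@H]1OC(C)(C)O[C@H]1[C@H](O)[C@H]1COC(C)(C)O1
F2 | step 6 | (Z)-N-(2,3:5,6-di-O-isopropylidene-α-D-mannofuranosyl) nitrone of (Z)-13-bromotridec-5-enal | [O-]/[N+](=C\CCC/C=C\CCCCCCCBr)[C@H]1O[C@H]([C@H]3COC(C)(C)O3)[C@@H]2OC(C)(C)O[C@H]12
F3 | step 6 | (3S,3aS,6aR)-3-(7-bromoheptyl)-1-(2,3:5,6-di-O-isopropylidene-α-D-mannofuranosyl)hexahydro-1H-cyclopenta[c]isoxazole | BrCCCCCCC[C@@H]1ON([C@H]2O[C@H]([C@H]4COC(C)(C)O4)[C@@H]3OC(C)(C)O[C@H]23)[C@@H]5CCC[C@H]15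
F4 | step 6 | (3S,3aS,6aR)-3-(7-bromoheptyl)hexahydro-1H-cyclopenta[c]isoxazole | BrCCCCCCC[C@@H]1ON[C@@H]2CCC[C@H]12
F5 | step 7 | [12-[(3S,3aS,6aR)-3-[7-(triphenylphosphonio)heptyl]hexahydro-1H-cyclopenta[c]isoxazol-1-yl]dodecyl]triphenylphosphonium dibromide | [Br-].[Br-].c1ccccc1[P+](c1ccccc1)(c1ccccc1)CCCCCCCCCCCCN1O[C@@H](CCCCCCC[P+](c3ccccc3)(c3ccccc3)c3ccccc3)[C@H]2CCC[C@H]21
F6 | step 7 | (3S,3aS,6aR)-1-[(12Z)-13-(pyridin-3-yl)tridec-12-en-1-yl]-3-[(7Z)-8-(pyridin-3-yl)oct-7-en-1-yl]hexahydro-1H-cyclopenta[c]isoxazole | c1cncc(/C=C\CCCCCCCCCCCN2O[C@@H](CCCCCC/C=C\c3cccnc3)[C@H]3CCC[C@H]32)c1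
F7 | step 2 | hex-5-yn-1-ol | C#CCCCCO
F8 | step 2 | 13-bromotridec-5-yn-1-ol | OCCCCC#CCCCCCCCBr
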